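## Structural features

The target 21 is a γ-butyrolactone, numbered here O1, C2 (carbonyl), C3, C4 and C5 (OCH2). Ring A (4-hydroxy-3-methoxyphenyl) is joined to C4 through a CH2 group, and ring B (3,4-dihydroxy-5-methoxyphenyl) sits on an exocyclic CH that is doubly bonded to C3. There is one stereocentre, C4 (S); it has no stereocentre as neighbour, but it stands next to the second stereochemical element, the trisubstituted C3=CH alkene, which is Z (ring B cis to the lactone carbonyl, trans to C4). The fragile groups are the Z-benzylidene lactone (isomerisation by light or by reversible conjugate addition), the lactone itself (base) and the free catechol of ring B, which is oxidised easily once deprotonated. The real difficulty is the alkene geometry: condensation of a preformed lactone with an aromatic aldehyde leads to the E isomer, so the Z geometry must come from a stereospecific process. The second difficulty is the absolute configuration at C4, whose three carbon substituents (two CH2 groups and an sp2 carbon) are too alike to be told apart late. The key step uses the fact that C4 bears an unsubstituted OCH2 (C5), the CH2 of ring A and C3: with C3 written as an aldehyde, C4 is the α-carbon of a 3-(ring A)propanal and C5 is one molecule of formaldehyde. An enamine aldol addition therefore makes the C4–C5 bond and the stereocentre at once and leaves C5 (alcohol) and C3 (aldehyde) at different oxidation levels, which later lets C3 become the alkyne on which the Z-alkene is built.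

## Logic of the disconnections

**21 from 20.** Only the three phenolic O–Si bonds are cut. Keeping all phenols silylated until the end means the acidic phenols and the oxidisable catechol never meet organometallic reagents, and the last step involves no C–C chemistry. The demand is a buffered fluoride source that spares the lactone, the Z-alkene and the catechol.

**20 from 19.** The C2–C3 and C2–O1 bonds are cut and C2 is removed as carbon monoxide. The reason is that an alkenyl iodide of fixed geometry is carbonylated with retention, and the C5 hydroxyl can only close the five-membered ring. The gain is an acyclic iodo alcohol without the carbonyl carbon. The demand is that CO insertion and ring closure outrun any isomerisation of the alkenylpalladium species.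

**19 from 18 from 17.** The C3–I bond is traced to a C3–Sn bond, and the C3–Sn and vinylic C–H bonds are cut back to a triple bond. Anti addition of H and tin is the one process that puts ring B cis to the future carbonyl carbon. The gain is that the geometric problem is reduced to an alkyne with no stereochemistry. The demand is anti addition with tin at C3, for which the free C5 hydroxyl of 17 serves as the directing group.

**17 from 16.** One aliphatic O–Si bond is cut. The C5 oxygen is carried as a triethylsilyl ether and not as a second TBS ether, because it must be freed while three aryl TBS ethers stay. Fluoride would strip the aryl ethers first, whereas mild acid removes only the primary triethylsilyl group.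

**16 from 9 and 13.** The sp–sp2 bond between the alkyne terminus and ring B is cut, and the alkynyl metal (14, then 15) is traced to the dibromoalkene. This divides the molecule into a ring A/C4 half and a ring B half of similar size. The demand is that the alkynylzinc species couples with an electron-rich aryl bromide; C4 is not acidic in this series, so its configuration is safe.

**9 from 8 from 7.** The C3=C bond is cut (one-carbon homologation of the aldehyde C3 with CBr4), then the O–Si bond at C5. The demand is a non-basic olefination and immediate protection, because 7 and 8 are α-branched aldehydes that can epimerise or eliminate.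

**7 from 5 and 6.** The C4–C5 bond is cut; this is the key disconnection. It removes the only stereocentre and leaves an achiral linear aldehyde and a one-carbon electrophile. The demand is catalyst-controlled face selectivity at the enamine, and mono-addition without dehydration.

**5 from 4 from 2 from 1.** No C–C bond is cut: the aldehyde comes from the primary alcohol, the alcohol (through 3) from anti-Markovnikov hydration of the allyl group, and the silyl ether from the phenol. The gain is a cheap bulk starting material that already holds ring A and all three side-chain carbons.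

**13 from 12 from 10.** Two O–Si bonds are cut, then the aryl C–O bond is traced (through 11) to an aryl C–CHO bond. The ortho-hydroxy aldehyde 10 already has bromine para to the hydroxyl, which is the ring B substitution pattern. The demand is clean aryl migration in the peroxide oxidation and complete double silylation of a hindered catechol.

## Other disconnections considered

**Alternative 1:** The cut is the O1–C5 bond, traced to the prochiral cyclobutanone A2 (3-(4-hydroxy-3-methoxybenzyl)cyclobutanone), in which C3 and C5 are enantiotopic CH2 groups. In the forward step a flavin-dependent Baeyer–Villiger monooxygenase with O2 and NADPH would insert oxygen on one side and give the lactone A1, (S)-4-(4-hydroxy-3-methoxybenzyl)dihydrofuran-2(3H)-one.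
- In its favour: A2 should be reachable from 2 in about three operations (ketene cycloaddition, dechlorination, desilylation), the oxidant is air, and the free phenol is tolerated in water. The stereocentre is also formed in a configurationally stable lactone and not in an epimerisable aldehyde; on that point the alternative is the better of the two.
- Against it here: A1 has C3 as a CH2 group, so the benzylidene unit would have to be added by condensation with an aromatic aldehyde, which favours the E isomer. An enzyme with the required S preference would also have to be found by screening.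
- Comparison: in structure it answers C4 only; in mechanism, active-site control may equal or exceed the small-molecule catalyst in selectivity but cannot be predicted in advance. In step economy up to the lactone stage it is the better plan, but that gain would be spent on the unsolved Z-alkene.

**Alternative 2:** The cut is the bond between the exocyclic CH and ring B. In the forward step Pd(OAc)2 with SPhos and K3PO4 would couple the (Z)-enol tosylate A4 with the ring B pinacol boronate A5 and give A3, the tris(methoxymethyl) ether of the target (3Z, 4S).
- In its favour: ring B enters in the last C–C bond formation, the coupling should retain the geometry of A4, and neither tin nor carbon monoxide is needed. On convergency and on reagent hazard it is the better plan.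
- Against it here: it creates no stereocentre, so C4 must come from a lactone of the A1 type. The geometry of A4 depends on kinetic control in the sulfonylation of a hydroxymethylene lactone, and A4 is a vinylogous sulfonic–carboxylic anhydride that aqueous base can attack by addition–elimination with loss of geometry. The three methoxymethyl ethers of A3 also need acid for removal, which endangers the Z-alkene and the lactone more than buffered fluoride does.
- Comparison: in mechanism, the chosen plan takes its geometry from an anti addition that is obligatory, the alternative from a selectivity that must be tuned. From the lactone stage the step count is about equal.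

**Alternative 3:** The cut is the C3–C4 bond together with two C–H bonds, back to the (Z)-cinnamyl arylpropiolate A7. In the forward step [Rh(cod)2]OTf with BINAP under H2 would form a rhodacyclopentene from alkyne and alkene and cleave it with hydrogen to give A6, the tris(tert-butyldimethylsilyl) ether of the target, identical with 20.
- In its favour: one step would form the ring bond, the stereocentre and the Z-alkene, the last as a mechanistic consequence of syn addition of C4 and H across the alkyne. The substrate A7 is a simple ester of two aryl C3 units and hydrogen is the only reagent. In step economy and convergency it is clearly the better plan.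
- Against it here: an ester tether prefers the conformation that holds alkyne and alkene apart, a 1,2-disubstituted aryl alkene inserts more slowly than a terminal one, so plain hydrogenation of alkyne or alkene may compete. The sense and level of asymmetric induction for this substitution pattern cannot be relied on beforehand.
- Comparison: the chosen plan separates the two stereochemical elements and gives each its own dependable control element (catalyst shielding for C4, anti hydrometalation for the alkene), at the price of roughly twice the step count.

Key step: step 4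

Assumption: the (S)-configured catalyst is assigned to the (R)-aldehyde 7 by the usual shielding model of diarylprolinol silyl ether enamines; if the sense were the reverse, the enantiomeric catalyst would be used with no other change.

## Route

Step 1
Reactants: 1 eugenol (4-allyl-2-methoxyphenol)
Product: 2 (4-allyl-2-methoxyphenoxy)(tert-butyl)dimethylsilane
Conditions: TBSCl, imidazole, DMF, rt
Reagents that add atoms: tert-butyldimethylsilyl chloride, CC(C)(C)[Si](C)(C)Cl
Why: Standard silylation of a phenol; the aryl TBS ether should survive all neutral, acidic and organometallic steps and is removed by fluoride at the end.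

Step 2
Reactants: 2 (4-allyl-2-methoxyphenoxy)(tert-butyl)dimethylsilane
Product: 4 3-[4-(tert-butyldimethylsilyloxy)-3-methoxyphenyl]propan-1-ol, via B-alkyl-9-borabicyclo[3.3.1]nonane 3 (not isolated)
Conditions: 9-BBN, THF, 0 °C to rt; then NaBO3·4H2O, H2O, rt
Reagents that add atoms: sodium perborate (hydroxyl oxygen), [Na+].[Na+].O[B-]1(O)OO[B-](O)(O)OO1
Why: Hydroboration–oxidation; the bulky borane adds boron to the terminal carbon of the allyl group, and perborate oxidises the C–B bond under conditions mild enough for the aryl silyl ether.

Step 3
Reactants: 4 3-[4-(tert-butyldimethylsilyloxy)-3-methoxyphenyl]propan-1-ol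
Product: 5 3-[4-(tert-butyldimethylsilyloxy)-3-methoxyphenyl]propanal
Conditions: TEMPO (10 mol%), PhI(OAc)2, CH2Cl2, rt
Reagents that add atoms: none
Why: Oxoammonium-mediated oxidation of a primary alcohol stops at the aldehyde and runs under near-neutral conditions that leave the silyl ether and the electron-rich ring alone.

Step 4
Reactants: 5 3-[4-(tert-butyldimethylsilyloxy)-3-methoxyphenyl]propanal; 6 formaldehyde (37% aqueous solution)
Product: 7 (R)-2-(hydroxymethyl)-3-[4-(tert-butyldimethylsilyloxy)-3-methoxyphenyl]propanal
Conditions: (S)-α,α-diphenylprolinol trimethylsilyl ether (10 mol%), 37% aq. HCHO (3 equiv), pH 7 buffer (KH2PO4/K2HPO4), toluene, rt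
Reagents that add atoms: none
Why: The secondary amine condenses with 5 to the E-configured anti enamine, one face of which is covered by the diphenyl(trimethylsilyloxy)methyl group. Monomeric formaldehyde, present in low equilibrium concentration in the buffered two-phase system, is attacked by the enamine β-carbon (the future C4) from the open face, which forms the C4–C5 bond; hydrolysis of the iminium ion releases 7 and returns the catalyst. The closest known reaction type is the diarylprolinol silyl ether-catalysed cross-aldol reaction (α-hydroxymethylation) of aliphatic aldehydes with aqueous formaldehyde. No ring is closed. The one new stereocentre, C4, is controlled by the single stereocentre of the catalyst: with the (S)-catalyst the electrophile should enter as in the Michael additions of the same enamines, which corresponds to R in 7 (CHO > CH2OH > CH2Ar) and to the S arrangement of C4 in 21. The step needs mono-hydroxymethylation in preference to self-aldol reaction, double addition and amine-mediated dehydration to the α-methylene aldehyde; the excess of the non-enolisable and very electrophilic formaldehyde suppresses self-condensation, the neutral buffer and the bulky catalyst disfavour elimination, and the α-branched product re-forms an enamine only slowly. The aryl silyl ether and the benzylic CH2 are spectators at pH 7. Crude 7 is not chromatographed but silylated at once, because the stereocentre α to the aldehyde can epimerise.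

Step 5
Reactants: 7 (R)-2-(hydroxymethyl)-3-[4-(tert-butyldimethylsilyloxy)-3-methoxyphenyl]propanal
Product: 8 (R)-3-[4-(tert-butyldimethylsilyloxy)-3-methoxyphenyl]-2-[(triethylsilyloxy)methyl]propanal
Conditions: TESCl, imidazole, CH2Cl2, 0 °C (crude 7)
Reagents that add atoms: chlorotriethylsilane, CC[Si](CC)(CC)Cl
Why: Fast silylation of the primary alcohol at low temperature blocks retro-aldol reaction, dehydration and hemiacetal formation; the triethylsilyl group is chosen because mild acid removes it later while aryl TBS ethers stay.

Step 6
Reactants: 8 (R)-3-[4-(tert-butyldimethylsilyloxy)-3-methoxyphenyl]-2-[(triethylsilyloxy)methyl]propanal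
Product: 9 (S)-tert-butyl{4-[4,4-dibromo-2-(triethylsilyloxymethyl)but-3-en-1-yl]-2-methoxyphenoxy}dimethylsilane
Conditions: CBr4, PPh3, 2,6-lutidine, CH2Cl2, 0 °C
Reagents that add atoms: carbon tetrabromide, BrC(Br)(Br)Br
Why: Ramirez dibromo-olefination (first stage of the Corey–Fuchs sequence) with a weakly basic ylide, buffered by lutidine to protect the silyl ethers; C4 is untouched, and the descriptor changes from R to S only because the CIP priorities change.

Step 7
Reactants: 10 5-bromo-2-hydroxy-3-methoxybenzaldehyde
Product: 12 5-bromo-3-methoxybenzene-1,2-diol, via aryl formate 11 (not isolated)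
Conditions: 30% H2O2, aq. NaOH, 0 °C to rt; then aq. HCl
Reagents that add atoms: hydrogen peroxide, OO
Why: Dakin oxidation; hydroperoxide adds to the aldehyde, the electron-rich ortho-hydroxyaryl group migrates to oxygen, and the formate 11 is hydrolysed in the same flask to the catechol.

Step 8
Reactants: 12 5-bromo-3-methoxybenzene-1,2-diol
Product: 13 5-bromo-1,2-bis(tert-butyldimethylsilyloxy)-3-methoxybenzene
Conditions: TBSCl, imidazole, DMAP (cat.), DMF, rt to 40 °C
Reagents that add atoms: tert-butyldimethylsilyl chloride, CC(C)(C)[Si](C)(C)Cl
Why: Double silylation of the catechol; this gives ring B the same fluoride-labile protection as ring A, so that one final step frees all three phenols.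

Step 9
Reactants: 9 (S)-tert-butyl{4-[4,4-dibromo-2-(triethylsilyloxymethyl)but-3-en-1-yl]-2-methoxyphenoxy}dimethylsilane; 13 5-bromo-1,2-bis(tert-butyldimethylsilyloxy)-3-methoxybenzene
Product: 16 (S)-{2-[4-(tert-butyldimethylsilyloxy)-3-methoxybenzyl]-4-[3,4-bis(tert-butyldimethylsilyloxy)-5-methoxyphenyl]but-3-yn-1-yloxy}triethylsilane, via lithium acetylide 14 (not isolated), via alkynylzinc chloride 15 (not isolated)
Conditions: n-BuLi (2.1 equiv), THF, −78 °C; ZnCl2, −78 to 0 °C; 13, Pd(PPh3)4 (5 mol%), THF, 60 °C
Reagents that add atoms: none
Why: Second stage of the Corey–Fuchs sequence (bromine–lithium exchange, 1,2-shift, deprotonation) gives acetylide 14, which is transmetalated to zinc and joined to the aryl bromide by Negishi coupling; the C4 hydrogen is not acidic in this series, so the stereocentre is safe.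

Step 10
Reactants: 16 (S)-{2-[4-(tert-butyldimethylsilyloxy)-3-methoxybenzyl]-4-[3,4-bis(tert-butyldimethylsilyloxy)-5-methoxyphenyl]but-3-yn-1-yloxy}triethylsilane
Product: 17 (S)-2-[4-(tert-butyldimethylsilyloxy)-3-methoxybenzyl]-4-[3,4-bis(tert-butyldimethylsilyloxy)-5-methoxyphenyl]but-3-yn-1-ol
Conditions: PPTS (cat.), MeOH/CH2Cl2, 0 °C to rt
Reagents that add atoms: none
Why: Acid-catalysed methanolysis cleaves a primary triethylsilyl ether much faster than aryl TBS ethers, which are labile to fluoride and base but robust towards mild acid.

Step 11
Reactants: 17 (S)-2-[4-(tert-butyldimethylsilyloxy)-3-methoxybenzyl]-4-[3,4-bis(tert-butyldimethylsilyloxy)-5-methoxyphenyl]but-3-yn-1-ol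
Product: 18 (2R,3Z)-4-[3,4-bis(tert-butyldimethylsilyloxy)-5-methoxyphenyl]-2-[4-(tert-butyldimethylsilyloxy)-3-methoxybenzyl]-3-(tributylstannyl)but-3-en-1-ol
Conditions: [Cp*RuCl]4 (2.5 mol%), Bu3SnH, CH2Cl2, rt
Reagents that add atoms: tributyltin hydride, CCCC[SnH](CCCC)CCCC
Why: Ruthenium-catalysed trans-hydrostannation; a hydrogen bond from the C5 hydroxyl to the chloride ligand should steer tin to the proximal alkyne carbon C3, and hydrogen is delivered anti to the benzylic carbon, so tin ends up cis to ring B (Z).

Step 12
Reactants: 18 (2R,3Z)-4-[3,4-bis(tert-butyldimethylsilyloxy)-5-methoxyphenyl]-2-[4-(tert-butyldimethylsilyloxy)-3-methoxybenzyl]-3-(tributylstannyl)but-3-en-1-ol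
Product: 19 (2R,3Z)-4-[3,4-bis(tert-butyldimethylsilyloxy)-5-methoxyphenyl]-2-[4-(tert-butyldimethylsilyloxy)-3-methoxybenzyl]-3-iodobut-3-en-1-ol
Conditions: I2, CH2Cl2, 0 °C, dark; aq. Na2S2O3
Reagents that add atoms: iodine, II
Why: Iododestannylation is an ipso substitution at the alkenyl carbon with retention of geometry; low temperature and exclusion of light guard against iodine-mediated isomerisation.

Step 13
Reactants: 19 (2R,3Z)-4-[3,4-bis(tert-butyldimethylsilyloxy)-5-methoxyphenyl]-2-[4-(tert-butyldimethylsilyloxy)-3-methoxybenzyl]-3-iodobut-3-en-1-ol
Product: 20 (3Z,4S)-3-[3,4-bis(tert-butyldimethylsilyloxy)-5-methoxybenzylidene]-4-[4-(tert-butyldimethylsilyloxy)-3-methoxybenzyl]dihydrofuran-2(3H)-one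
Conditions: Pd(PPh3)4 (5 mol%), CO (1 atm), Et3N, THF/MeCN, 60 °C
Reagents that add atoms: carbon monoxide, [C-]#[O+]
Why: Carbonylative lactonization; zerovalent palladium inserts into the C–I bond with retention, CO insertion gives the acylpalladium species, and the C5 hydroxyl attacks the acyl carbon to close the five-membered lactone, leaving ring B cis to the new carbonyl.

Step 14
Reactants: 20 (3Z,4S)-3-[3,4-bis(tert-butyldimethylsilyloxy)-5-methoxybenzylidene]-4-[4-(tert-butyldimethylsilyloxy)-3-methoxybenzyl]dihydrofuran-2(3H)-one
Product: 21 (3Z,4S)-3-(3,4-dihydroxy-5-methoxybenzylidene)-4-(4-hydroxy-3-methoxybenzyl)dihydrofuran-2(3H)-one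
Conditions: Bu4NF, AcOH (1:1), THF, 0 °C, argon, dark
Reagents that add atoms: none
Why: Fluoride cleaves the three aryl silyl ethers; acetic acid protonates the phenoxides as they form, so that the catechol is not oxidised and the lactone and Z-alkene are not exposed to base.

## Compound list

1 | eugenol (4-allyl-2-methoxyphenol) | COc1cc(CC=C)ccc1O | starting material
2 | (4-allyl-2-methoxyphenoxy)(tert-butyl)dimethylsilane | COc1cc(CC=C)ccc1O[Si](C)(C)C(C)(C)C | intermediate
3 | 9-{3-[4-(tert-butyldimethylsilyloxy)-3-methoxyphenyl]propyl}-9-borabicyclo[3.3.1]nonane | COc1cc(CCCB2C3CCCC2CCC3)ccc1O[Si](C)(C)C(C)(C)C | intermediate (not isolated)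
4 | 3-[4-(tert-butyldimethylsilyloxy)-3-methoxyphenyl]propan-1-ol | COc1cc(CCCO)ccc1O[Si](C)(C)C(C)(C)C | intermediate
5 | 3-[4-(tert-butyldimethylsilyloxy)-3-methoxyphenyl]propanal | COc1cc(CCC=O)ccc1O[Si](C)(C)C(C)(C)C | intermediate
6 | formaldehyde | C=O | starting material
7 | (R)-2-(hydroxymethyl)-3-[4-(tert-butyldimethylsilyloxy)-3-methoxyphenyl]propanal | COc1cc(C[C@@H](C=O)CO)ccc1O[Si](C)(C)C(C)(C)C | intermediate
8 | (R)-3-[4-(tert-butyldimethylsilyloxy)-3-methoxyphenyl]-2-[(triethylsilyloxy)methyl]propanal | COc1cc(C[C@@H](C=O)CO[Si](CC)(CC)CC)ccc1O[Si](C)(C)C(C)(C)C | intermediate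
9 | (S)-tert-butyl{4-[4,4-dibromo-2-(triethylsilyloxymethyl)but-3-en-1-yl]-2-methoxyphenoxy}dimethylsilane | COc1cc(C[C@@H](C=C(Br)Br)CO[Si](CC)(CC)CC)ccc1O[Si](C)(C)C(C)(C)C | intermediate
10 | 5-bromo-2-hydroxy-3-methoxybenzaldehyde | COc1cc(Br)cc(C=O)c1O | starting material
11 | 5-bromo-2-hydroxy-3-methoxyphenyl formate | COc1cc(Br)cc(OC=O)c1O | intermediate (not isolated)
12 | 5-bromo-3-methoxybenzene-1,2-diol | COc1cc(Br)cc(O)c1O | intermediate
13 | 5-bromo-1,2-bis(tert-butyldimethylsilyloxy)-3-methoxybenzene | COc1cc(Br)cc(O[Si](C)(C)C(C)(C)C)c1O[Si](C)(C)C(C)(C)C | intermediate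
14 | lithium (S)-3-[4-(tert-butyldimethylsilyloxy)-3-methoxybenzyl]-4-(triethylsilyloxy)but-1-yn-1-ide | COc1cc(C[C@@H](C#C[Li])CO[Si](CC)(CC)CC)ccc1O[Si](C)(C)C(C)(C)C | intermediate (not isolated)
15 | chloro{(S)-3-[4-(tert-butyldimethylsilyloxy)-3-methoxybenzyl]-4-(triethylsilyloxy)but-1-yn-1-yl}zinc | COc1cc(C[C@@H](C#C[Zn]Cl)CO[Si](CC)(CC)CC)ccc1O[Si](C)(C)C(C)(C)C | intermediate (not isolated)
16 | (S)-{2-[4-(tert-butyldimethylsilyloxy)-3-methoxybenzyl]-4-[3,4-bis(tert-butyldimethylsilyloxy)-5-methoxyphenyl]but-3-yn-1-yloxy}triethylsilane | COc1cc(C[C@@H](C#Cc2cc(O[Si](C)(C)C(C)(C)C)c(O[Si](C)(C)C(C)(C)C)c(OC)c2)CO[Si](CC)(CC)CC)ccc1O[Si](C)(C)C(C)(C)C | intermediate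
17 | (S)-2-[4-(tert-butyldimethylsilyloxy)-3-methoxybenzyl]-4-[3,4-bis(tert-butyldimethylsilyloxy)-5-methoxyphenyl]but-3-yn-1-ol | COc1cc(C[C@@H](C#Cc2cc(O[Si](C)(C)C(C)(C)C)c(O[Si](C)(C)C(C)(C)C)c(OC)c2)CO)ccc1O[Si](C)(C)C(C)(C)C | intermediate
18 | (2R,3Z)-4-[3,4-bis(tert-butyldimethylsilyloxy)-5-methoxyphenyl]-2-[4-(tert-butyldimethylsilyloxy)-3-methoxybenzyl]-3-(tributylstannyl)but-3-en-1-ol | COc1cc(C[C@@H](/C(=C/c2cc(O[Si](C)(C)C(C)(C)C)c(O[Si](C)(C)C(C)(C)C)c(OC)c2)[Sn](CCCC)(CCCC)CCCC)CO)ccc1O[Si](C)(C)C(C)(C)C | intermediate
19 | (2R,3Z)-4-[3,4-bis(tert-butyldimethylsilyloxy)-5-methoxyphenyl]-2-[4-(tert-butyldimethylsilyloxy)-3-methoxybenzyl]-3-iodobut-3-en-1-ol | COc1cc(C[C@@H](/C(I)=C/c2cc(O[Si](C)(C)C(C)(C)C)c(O[Si](C)(C)C(C)(C)C)c(OC)c2)CO)ccc1O[Si](C)(C)C(C)(C)C | intermediate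
20 | (3Z,4S)-3-[3,4-bis(tert-butyldimethylsilyloxy)-5-methoxybenzylidene]-4-[4-(tert-butyldimethylsilyloxy)-3-methoxybenzyl]dihydrofuran-2(3H)-one | COc1cc(C[C@@H]2COC(=O)/C2=C\c2cc(O[Si](C)(C)C(C)(C)C)c(O[Si](C)(C)C(C)(C)C)c(OC)c2)ccc1O[Si](C)(C)C(C)(C)C | intermediate
21 | (3Z,4S)-3-(3,4-dihydroxy-5-methoxybenzylidene)-4-(4-hydroxy-3-methoxybenzyl)dihydrofuran-2(3H)-one | COc1cc(C[C@@H]2COC(=O)/C2=C\c2cc(O)c(O)c(OC)c2)ccc1O | target

## Step count and least certain steps

Total step count: 14. Longest linear sequence: 12 steps (steps 1 to 6 and 9 to 14, from 1 to 21); steps 7 and 8 are the two-step branch to 13.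

**Step 4 (key step).** The most likely failures are erosion of enantiomeric purity and loss of material. The first would come from reversible enamine formation on the α-branched product or from epimerisation during the silylation that follows. The second would come from amine-mediated dehydration to the α-methylene aldehyde or from hemiacetal oligomers with excess formaldehyde. The fallback replaces catalyst control by auxiliary control; it sets out from 5 and returns at 8.
- 5 would be oxidised (NaClO2, NaH2PO4, 2-methyl-2-butene) to 3-[4-(tert-butyldimethylsilyloxy)-3-methoxyphenyl]propanoic acid F1.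
- F1 would be activated with pivaloyl chloride and Et3N as the mixed pivalic anhydride F2 and transferred to (S)-4-benzyl-2-oxazolidinone in the presence of LiCl, giving the N-acyl oxazolidinone F3.
- Formation of the titanium enolate (TiCl4, i-Pr2NEt, CH2Cl2, 0 °C) and reaction with s-trioxane/TiCl4 should give the (R)-hydroxymethyl imide F4, the benzyl group of the auxiliary covering one face of the chelated Z-enolate.
- Transamination with MeNHOMe·HCl/AlMe3 should give the hydroxy Weinreb amide F5, silylation (TESCl, imidazole) the silylated Weinreb amide F6, and reduction with i-Bu2AlH at −78 °C the aldehyde 8.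

**Step 11.** The most likely failure is insufficient regiocontrol, with tin delivered to the benzylic alkyne carbon. The directing hydroxyl is one carbon further from the triple bond than in the propargylic cases, and the aryl group polarises the alkyne; some syn addition is a second risk. The fallback gives up anti hydrometalation; it sets out from 17 and returns at 20. Palladium-catalysed cyclocarbonylation of 17 (Pd2(dba)3, 1,4-bis(diphenylphosphino)butane, CO/H2, CH2Cl2, 90 °C) proceeds by syn addition and should give the (3E,4S)-benzylidene lactone F7. Irradiation of F7 at 365 nm with a triplet sensitiser such as thioxanthone should then set up a photostationary mixture, from which 20 is separated and the E isomer returned to the irradiation.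

**Step 9.** The most likely failures are incomplete conversion of the carbenoid into the acetylide and slow oxidative addition of the electron-rich aryl bromide, so that protonation and oxidative dimerisation of the alkynyl metal compete. The fallback isolates the alkyne and changes the coupling type; it sets out from 9 and returns at 16. Treatment of 9 with n-BuLi at −78 °C and quenching with aq. NH4Cl should give the terminal alkyne (S)-tert-butyl{4-[2-(triethylsilyloxymethyl)but-3-yn-1-yl]-2-methoxyphenoxy}dimethylsilane F8. Purified F8 would then be joined to 13 by a copper-cocatalysed Sonogashira coupling (PdCl2(PPh3)2, CuI, i-Pr2NH, 60 °C) to give 16.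

**Step 13.** The most likely failures are geometric scrambling at the alkenyl- or acylpalladium stage at 60 °C, and reduction of the C–I bond when oxidative addition into the hindered iodide is slow. The fallback replaces the palladium carbonylation by polar organolithium chemistry; it sets out from 19 and returns at 20. Deprotonation of the hydroxyl with MeLi (1 equiv), iodine–lithium exchange with t-BuLi (2 equiv) in THF at −78 °C (alkenyllithium species of this type hold their configuration at that temperature), and trapping with CO2 should give after acidification the hydroxy acid (2Z)-3-[3,4-bis(tert-butyldimethylsilyloxy)-5-methoxyphenyl]-2-{(2S)-1-hydroxy-3-[4-(tert-butyldimethylsilyloxy)-3-methoxyphenyl]propan-2-yl}prop-2-enoic acid F9. F9 should lactonise to 20 on standing or with catalytic PPTS.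

## Further compounds

F1 | step 4 | 3-[4-(tert-butyldimethylsilyloxy)-3-methoxyphenyl]propanoic acid | COc1cc(CCC(=O)O)ccc1O[Si](C)(C)C(C)(C)C
F2 | step 4 | 3-[4-(tert-butyldimethylsilyloxy)-3-methoxyphenyl]propanoic pivalic anhydride | COc1cc(CCC(=O)OC(=O)C(C)(C)C)ccc1O[Si](C)(C)C(C)(C)C
F3 | step 4 | (S)-4-benzyl-3-{3-[4-(tert-butyldimethylsilyloxy)-3-methoxyphenyl]propanoyl}oxazolidin-2-one | COc1cc(CCC(=O)N2[C@@H](Cc3ccccc3)COC2=O)ccc1O[Si](C)(C)C(C)(C)C
F4 | step 4 | (S)-4-benzyl-3-{(R)-2-(hydroxymethyl)-3-[4-(tert-butyldimethylsilyloxy)-3-methoxyphenyl]propanoyl}oxazolidin-2-one | COc1cc(C[C@@H](C(=O)N2[C@@H](Cc3ccccc3)COC2=O)CO)ccc1O[Si](C)(C)C(C)(C)C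
F5 | step 4 | (R)-3-hydroxy-N-methoxy-N-methyl-2-[4-(tert-butyldimethylsilyloxy)-3-methoxybenzyl]propanamide | COc1cc(C[C@@H](C(=O)N(C)OC)CO)ccc1O[Si](C)(C)C(C)(C)C
F6 | step 4 | (R)-N-methoxy-N-methyl-2-[4-(tert-butyldimethylsilyloxy)-3-methoxybenzyl]-3-(triethylsilyloxy)propanamide | COc1cc(C[C@@H](C(=O)N(C)OC)CO[Si](CC)(CC)CC)ccc1O[Si](C)(C)C(C)(C)C
F7 | step 11 | (3E,4S)-3-[3,4-bis(tert-butyldimethylsilyloxy)-5-methoxybenzylidene]-4-[4-(tert-butyldimethylsilyloxy)-3-methoxybenzyl]dihydrofuran-2(3H)-one | COc1cc(C[C@@H]2COC(=O)/C2=C/c2cc(O[Si](C)(C)C(C)(C)C)c(O[Si](C)(C)C(C)(C)C)c(OC)c2)ccc1O[Si](C)(C)C(C)(C)C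
F8 | step 9 | (S)-tert-butyl{4-[2-(triethylsilyloxymethyl)but-3-yn-1-yl]-2-methoxyphenoxy}dimethylsilane | COc1cc(C[C@@H](C#C)CO[Si](CC)(CC)CC)ccc1O[Si](C)(C)C(C)(C)C
F9 | step 13 | (2Z)-3-[3,4-bis(tert-butyldimethylsilyloxy)-5-methoxyphenyl]-2-{(2S)-1-hydroxy-3-[4-(tert-butyldimethylsilyloxy)-3-methoxyphenyl]propan-2-yl}prop-2-enoic acid | COc1cc(C[C@@H](/C(C(=O)O)=C/c2cc(O[Si](C)(C)C(C)(C)C)c(O[Si](C)(C)C(C)(C)C)c(OC)c2)CO)ccc1O[Si](C)(C)C(C)(C)C
A1 | alternative 1 | (S)-4-(4-hydroxy-3-methoxybenzyl)dihydrofuran-2(3H)-one | COc1cc(C[C@@H]2COC(=O)C2)ccc1O
A2 | alternative 1 | 3-(4-hydroxy-3-methoxybenzyl)cyclobutan-1-one | COc1cc(CC2CC(=O)C2)ccc1O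
A3 | alternative 2 | (3Z,4S)-3-[5-methoxy-3,4-bis(methoxymethoxy)benzylidene]-4-[3-methoxy-4-(methoxymethoxy)benzyl]dihydrofuran-2(3H)-one | COCOc1ccc(C[C@@H]2COC(=O)/C2=C\c2cc(OCOC)c(OCOC)c(OC)c2)cc1OC
A4 | alternative 2 | (3Z,4S)-4-[3-methoxy-4-(methoxymethoxy)benzyl]-3-[(tosyloxy)methylene]dihydrofuran-2(3H)-one | COCOc1ccc(C[C@@H]2COC(=O)/C2=C\OS(=O)(=O)c2ccc(C)cc2)cc1OC
A5 | alternative 2 | 2-[5-methoxy-3,4-bis(methoxymethoxy)phenyl]-4,4,5,5-tetramethyl-1,3,2-dioxaborolane | COCOc1cc(B2OC(C)(C)C(C)(C)O2)cc(OC)c1OCOC
A6 | alternative 3 | (3Z,4S)-3-[3,4-bis(tert-butyldimethylsilyloxy)-5-methoxybenzylidene]-4-[4-(tert-butyldimethylsilyloxy)-3-methoxybenzyl]dihydrofuran-2(3H)-one | COc1cc(C[C@@H]2COC(=O)/C2=C\c2cc(O[Si](C)(C)C(C)(C)C)c(O[Si](C)(C)C(C)(C)C)c(OC)c2)ccc1O[Si](C)(C)C(C)(C)C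
A7 | alternative 3 | (Z)-3-[4-(tert-butyldimethylsilyloxy)-3-methoxyphenyl]allyl 3-[3,4-bis(tert-butyldimethylsilyloxy)-5-methoxyphenyl]propiolate | COc1cc(/C=C\COC(=O)C#Cc2cc(O[Si](C)(C)C(C)(C)C)c(O[Si](C)(C)C(C)(C)C)c(OC)c2)ccc1O[Si](C)(C)C(C)(C)C
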